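**Retrosynthetic overview**
- Benzofuran ring (formed last): Sonogashira coupling and 5-endo-dig annulation of a 5-ethynyl-2,3-dihydrobenzofuran with the o-iodophenol made from dihydroconiferyl alcohol.
- Dihydrobenzofuran ring (formed first): O1–C2 bond by p-quinone-methide closure of a 2-aryl-1-arylpropane-1,3-diol; the trans C2 centre follows from C3.
- C2–C3 bond and the C3 stereocentre: L-proline enamine cross-aldol of a lactol-masked (2-hydroxyaryl)acetaldehyde with vanillin acetate, reduced in situ with NaBH4.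
- Lactol: from 5-allylvanillin by aldehyde-to-alkyne homologation and ozonolysis of the allyl group.

Assumption: 5-allylvanillin, vanillin acetate and dihydroconiferyl alcohol are taken as catalogue compounds (5-allylvanillin is otherwise two steps from vanillin by O-allylation and Claisen rearrangement).
Assumption: the sense of induction of L-proline is taken from the Houk–List model by analogy with the propanal/aryl aldehyde cross-aldol; nothing here has been run.

**Route**

Step 1
Reactants: 1 4-hydroxy-3-methoxy-5-(prop-2-en-1-yl)benzaldehyde (5-allylvanillin)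
Product: 2 4-ethynyl-2-methoxy-6-(prop-2-en-1-yl)phenol
Conditions: dimethyl (1-diazo-2-oxopropyl)phosphonate (2.0 equiv), K2CO3 (3.0 equiv), MeOH, 0 °C to rt, 24 h
Reagents that add atoms: dimethyl (1-diazo-2-oxopropyl)phosphonate (Bestmann–Ohira reagent), COP(=O)(OC)C(=[N+]=[N-])C(C)=O
Why: Seyferth–Gilbert homologation in its Ohira–Bestmann form: methoxide unmasks dimethyl (diazomethyl)phosphonate, its anion olefinates the aldehyde, and loss of N2 with 1,2-hydride shift of the alkylidene carbene gives the terminal alkyne, with excess reagent and base offsetting the low electrophilicity of the phenoxide-conjugated aldehyde and the allyl group staying inert.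

Step 2
Reactants: 2 4-ethynyl-2-methoxy-6-(prop-2-en-1-yl)phenol
Product: 5 5-ethynyl-7-methoxy-2,3-dihydro-1-benzofuran-2-ol, via secondary ozonide 3 (not isolated), via open-chain aldehyde 4 (not isolated)
Conditions: O3, CH2Cl2, −78 °C (stopped at 1.0 equiv uptake); then Me2S, −78 °C to rt
Reagents that add atoms: ozone, [O-][O+]=O
Why: Criegee ozonolysis: the isolated terminal alkene reacts with ozone far faster than the aryl alkyne or the phenol ring at −78 °C, reductive work-up gives the aryl acetaldehyde, and this closes onto the ortho-phenol to the five-membered hemiacetal (racemic at the hemiacetal carbon, which is of no consequence).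

Step 3
Reactants: 5 5-ethynyl-7-methoxy-2,3-dihydro-1-benzofuran-2-ol; 6 4-formyl-2-methoxyphenyl acetate (vanillin acetate)
Product: 8 4-[(1R,2R)-2-(5-ethynyl-2-hydroxy-3-methoxyphenyl)-1,3-dihydroxypropyl]-2-methoxyphenyl acetate, via aldol adduct 7 (not isolated)
Conditions: L-proline (30 mol%), 6 (3 equiv), DMF, 4 °C, 48 h; then MeOH, NaBH4, −20 °C
Reagents that add atoms: none
Why: Proposed new method: an L-proline enamine cross-aldol in which the donor is the lactol 5, acting as a slow-release reservoir of the self-condensation-prone aryl acetaldehyde 4, whose E-enamine attacks carboxylic-acid-bound 6 through the Houk–List chair transition state to set the α-carbon as (S) (this becomes C3 (R) of the target), the adduct re-closing to a lactol that shields the epimerisable α-aryl centre until NaBH4 fixes it as the alcohol; the closest known reaction type is the proline-catalysed direct cross-aldol of aliphatic aldehyde donors with aryl aldehydes, which has not been shown for 2-hydroxy-2,3-dihydrobenzofuran donors.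

Step 4
Reactants: 8 4-[(1R,2R)-2-(5-ethynyl-2-hydroxy-3-methoxyphenyl)-1,3-dihydroxypropyl]-2-methoxyphenyl acetate
Product: 10 4-[(2S,3R)-5-ethynyl-3-(hydroxymethyl)-7-methoxy-2,3-dihydro-1-benzofuran-2-yl]-2-methoxyphenol, via free phenol diol 9 (not isolated)
Conditions: K2CO3 (10 mol%), MeOH, 0 °C; evaporate; then TsOH·H2O (30 mol%), CH2Cl2/THF 4:1 (5 mM), 0 °C to rt
Reagents that add atoms: none
Why: Base-catalysed transesterification frees the para-phenol, after which acid ionises the benzylic alcohol to a p-quinone methide that the ortho-phenol traps in a 5-exo oxa-1,6-addition (biomimetic phenylcoumaran closure), the C–O bond forming anti to the C3 substituent so that both C1 epimers of 9 converge on the 2,3-trans product and C2 is set as (S) under control of the (R) centre from step 3.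

Step 5
Reactants: 11 4-(3-hydroxypropyl)-2-methoxyphenol (dihydroconiferyl alcohol)
Product: 12 4-(3-hydroxypropyl)-2-iodo-6-methoxyphenol
Conditions: I2 (1.05 equiv), NaHCO3 (1.5 equiv), THF/H2O 1:1, 0 °C to rt
Reagents that add atoms: iodine, II
Why: Electrophilic aromatic iodination of the phenoxide, directed to the only free position ortho to OH because the para position carries the hydroxypropyl chain.

Step 6
Reactants: 10 4-[(2S,3R)-5-ethynyl-3-(hydroxymethyl)-7-methoxy-2,3-dihydro-1-benzofuran-2-yl]-2-methoxyphenol; 12 4-(3-hydroxypropyl)-2-iodo-6-methoxyphenol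
Product: 14 4-[(2S,3R)-3-(hydroxymethyl)-5-[5-(3-hydroxypropyl)-7-methoxy-1-benzofuran-2-yl]-7-methoxy-2,3-dihydro-1-benzofuran-2-yl]-2-methoxyphenol, via o-alkynylphenol 13 (not isolated)
Conditions: PdCl2(PPh3)2 (5 mol%), CuI (10 mol%), Et3N (5 equiv), DMF, degassed, rt then 70 °C
Reagents that add atoms: none
Why: Sonogashira coupling followed in the same pot by 5-endo-dig hydroalkoxylation of the o-alkynylphenol (Castro–Stephens/Larock-type benzofuran annulation, as used for egonol-type 2-aryl-7-methoxybenzofurans), under conditions that leave the free phenols, the alcohols and both stereocentres untouched.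

**Compound list**

1 | 4-hydroxy-3-methoxy-5-(prop-2-en-1-yl)benzaldehyde (5-allylvanillin) | COc1cc(C=O)cc(CC=C)c1O | starting material
2 | 4-ethynyl-2-methoxy-6-(prop-2-en-1-yl)phenol | COc1cc(C#C)cc(CC=C)c1O | intermediate
3 | 4-ethynyl-2-methoxy-6-[(1,2,4-trioxolan-3-yl)methyl]phenol (secondary ozonide) | COc1cc(C#C)cc(CC2OCOO2)c1O | intermediate (not isolated)
4 | (5-ethynyl-2-hydroxy-3-methoxyphenyl)acetaldehyde | COc1cc(C#C)cc(CC=O)c1O | intermediate (not isolated)
5 | 5-ethynyl-7-methoxy-2,3-dihydro-1-benzofuran-2-ol (lactol of 4, racemic at C2) | COc1cc(C#C)cc2CC(O)Oc12 | intermediate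
6 | 4-formyl-2-methoxyphenyl acetate (vanillin acetate) | CC(=O)Oc1ccc(C=O)cc1OC | starting material
7 | (2S,3R)-3-[4-(acetyloxy)-3-methoxyphenyl]-2-(5-ethynyl-2-hydroxy-3-methoxyphenyl)-3-hydroxypropanal (anti aldol adduct, drawn open-chain, rests as its lactol) | O=C[C@@H](c1cc(C#C)cc(OC)c1O)[C@@H](O)c1ccc(OC(C)=O)c(OC)c1 | intermediate (not isolated)
8 | 4-[(1R,2R)-2-(5-ethynyl-2-hydroxy-3-methoxyphenyl)-1,3-dihydroxypropyl]-2-methoxyphenyl acetate (major anti diastereomer; the (1S,2R) epimer converges in step 4) | CC(=O)Oc1ccc(cc1OC)[C@H](O)[C@@H](CO)c1cc(C#C)cc(OC)c1O | intermediate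
9 | (1R,2R)-2-(5-ethynyl-2-hydroxy-3-methoxyphenyl)-1-(4-hydroxy-3-methoxyphenyl)propane-1,3-diol | COc1cc(ccc1O)[C@H](O)[C@@H](CO)c1cc(C#C)cc(OC)c1O | intermediate (not isolated)
10 | 4-[(2S,3R)-5-ethynyl-3-(hydroxymethyl)-7-methoxy-2,3-dihydro-1-benzofuran-2-yl]-2-methoxyphenol | COc1cc([C@H]2Oc3c(OC)cc(C#C)cc3[C@@H]2CO)ccc1O | intermediate
11 | 4-(3-hydroxypropyl)-2-methoxyphenol (dihydroconiferyl alcohol) | COc1cc(CCCO)ccc1O | starting material
12 | 4-(3-hydroxypropyl)-2-iodo-6-methoxyphenol | COc1cc(CCCO)cc(I)c1O | intermediate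
13 | 4-[(2S,3R)-5-{[2-hydroxy-5-(3-hydroxypropyl)-3-methoxyphenyl]ethynyl}-3-(hydroxymethyl)-7-methoxy-2,3-dihydro-1-benzofuran-2-yl]-2-methoxyphenol | COc1cc([C@H]2Oc3c(OC)cc(C#Cc4cc(CCCO)cc(OC)c4O)cc3[C@@H]2CO)ccc1O | intermediate (not isolated)
14 | 4-[(2S,3R)-3-(hydroxymethyl)-5-[5-(3-hydroxypropyl)-7-methoxy-1-benzofuran-2-yl]-7-methoxy-2,3-dihydro-1-benzofuran-2-yl]-2-methoxyphenol (CNP0308311.1) | COc1cc([C@H]2Oc3c(OC)cc(-c4cc5cc(CCCO)cc(OC)c5o4)cc3[C@@H]2CO)ccc1O | target

**Step count and risks**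

Total steps: 6. Longest linear sequence: 5 (1 → 2 → 5 → 8 → 10 → 14); step 5 makes the coupling partner 12 in parallel.

The three steps most likely to fail:

Step 1 (homologation of a phenoxide-deactivated aldehyde; may stall). Fallback, setting out from 1 and coming back at 2: silylate the phenol (t-BuMe2SiCl, imidazole, DMF) to 4-[(tert-butyldimethylsilyl)oxy]-3-methoxy-5-(prop-2-en-1-yl)benzaldehyde F1, which is no longer a phenoxide. Corey–Fuchs olefination (CBr4, PPh3, CH2Cl2, 0 °C) gives tert-butyl[4-(2,2-dibromoethenyl)-2-methoxy-6-(prop-2-en-1-yl)phenoxy]dimethylsilane F2. n-BuLi (2.2 equiv, THF, −78 °C, then NH4Cl) effects the Fritsch–Buttenberg–Wiechell rearrangement to tert-butyl[4-ethynyl-2-methoxy-6-(prop-2-en-1-yl)phenoxy]dimethylsilane F3, and Bu4NF (THF, 0 °C) returns 2.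

Step 2 (ozone may also attack the electron-rich phenol ring or the alkyne, and the lactol can dehydrate to a benzofuran on acidic silica). Fallback, setting out from 2 and coming back at 5: Upjohn dihydroxylation (OsO4 2 mol%, N-methylmorpholine N-oxide, acetone/H2O) gives 3-(5-ethynyl-2-hydroxy-3-methoxyphenyl)propane-1,2-diol F4. Malaprade glycol cleavage (NaIO4 on silica, CH2Cl2, 0 °C, a few minutes) then gives 4, which closes to 5 without any exposure to ozone.

Step 3 (the proposed new step). The lactol may open too slowly to feed the enamine cycle, the aryl acetate of 6 may acylate proline, or the ee may be low; the ee is to be checked by chiral HPLC on 10. The fallback uses known chemistry only (a Lewis-base-catalysed, SiCl4-mediated Mukaiyama aldol of an ester silyl ketene acetal, Denmark type). It sets out from 5 and comes back at 9: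
- Oxidise the lactol (TEMPO 10 mol%, PhI(OAc)2, CH2Cl2) to 5-ethynyl-7-methoxy-1-benzofuran-2(3H)-one F5.
- Open it with MeOH/Et3N to methyl (5-ethynyl-2-hydroxy-3-methoxyphenyl)acetate F6, and silylate (t-BuMe2SiCl, imidazole, DMF) to methyl {2-[(tert-butyldimethylsilyl)oxy]-5-ethynyl-3-methoxyphenyl}acetate F7.
- Enolise and trap (LiN(iPr)2 1.05 equiv, Me3SiCl, THF, −78 °C) to tert-butyl{4-ethynyl-2-methoxy-6-[2-methoxy-2-(trimethylsilyloxy)ethenyl]phenoxy}dimethylsilane F8.
- Add F8 to 6 with SiCl4 (1.1 equiv) and a chiral binaphthyl-2,2'-diamine-derived bisphosphoramide (5 mol%) in CH2Cl2 at −78 °C. The catalyst antipode is chosen to give the (2S) centre, and this gives the anti adduct methyl (2S,3R)-3-[4-(acetyloxy)-3-methoxyphenyl]-2-{2-[(tert-butyldimethylsilyl)oxy]-5-ethynyl-3-methoxyphenyl}-3-hydroxypropanoate F9.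
- LiAlH4 (THF, 0 °C) reduces the ester and cleaves the aryl acetate to (1R,2R)-2-{2-[(tert-butyldimethylsilyl)oxy]-5-ethynyl-3-methoxyphenyl}-1-(4-hydroxy-3-methoxyphenyl)propane-1,3-diol F10.
- Bu4NF (THF, 0 °C) gives 9, which is cyclised with TsOH·H2O as in step 4.

**Further compounds**

F1 | step 1 | 4-[(tert-butyldimethylsilyl)oxy]-3-methoxy-5-(prop-2-en-1-yl)benzaldehyde | COc1cc(C=O)cc(CC=C)c1O[Si](C)(C)C(C)(C)C
F2 | step 1 | tert-butyl[4-(2,2-dibromoethenyl)-2-methoxy-6-(prop-2-en-1-yl)phenoxy]dimethylsilane | COc1cc(C=C(Br)Br)cc(CC=C)c1O[Si](C)(C)C(C)(C)C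
F3 | step 1 | tert-butyl[4-ethynyl-2-methoxy-6-(prop-2-en-1-yl)phenoxy]dimethylsilane | COc1cc(C#C)cc(CC=C)c1O[Si](C)(C)C(C)(C)C
F4 | step 2 | 3-(5-ethynyl-2-hydroxy-3-methoxyphenyl)propane-1,2-diol | COc1cc(C#C)cc(CC(O)CO)c1O
F5 | step 3 | 5-ethynyl-7-methoxy-1-benzofuran-2(3H)-one | COc1cc(C#C)cc2CC(=O)Oc12
F6 | step 3 | methyl (5-ethynyl-2-hydroxy-3-methoxyphenyl)acetate | COC(=O)Cc1cc(C#C)cc(OC)c1O
F7 | step 3 | methyl {2-[(tert-butyldimethylsilyl)oxy]-5-ethynyl-3-methoxyphenyl}acetate | COC(=O)Cc1cc(C#C)cc(OC)c1O[Si](C)(C)C(C)(C)C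
F8 | step 3 | tert-butyl{4-ethynyl-2-methoxy-6-[2-methoxy-2-(trimethylsilyloxy)ethenyl]phenoxy}dimethylsilane | COC(O[Si](C)(C)C)=Cc1cc(C#C)cc(OC)c1O[Si](C)(C)C(C)(C)C
F9 | step 3 | methyl (2S,3R)-3-[4-(acetyloxy)-3-methoxyphenyl]-2-{2-[(tert-butyldimethylsilyl)oxy]-5-ethynyl-3-methoxyphenyl}-3-hydroxypropanoate | COC(=O)[C@@H](c1cc(C#C)cc(OC)c1O[Si](C)(C)C(C)(C)C)[C@@H](O)c1ccc(OC(C)=O)c(OC)c1
F10 | step 3 | (1R,2R)-2-{2-[(tert-butyldimethylsilyl)oxy]-5-ethynyl-3-methoxyphenyl}-1-(4-hydroxy-3-methoxyphenyl)propane-1,3-diol | COc1cc(ccc1O)[C@H](O)[C@@H](CO)c1cc(C#C)cc(OC)c1O[Si](C)(C)C(C)(C)C
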